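**Plan**
Retrosynthesis: cut C4–C5 (the methyl-bearing sp2 carbon of the C3=C4 alkene and the neighbouring CH2), which opens the 14-membered carbocycle and with it the bridge across C8/C11 of the 1,2-dioxane; then O–C11 and O–C8 of the dioxane (allylic C11 electrophile, C7–C8 epoxide, H2O2); then C11–C12 (alkenyl + aldehyde); then C1–C2 and the lactone C–O (ester-bearing allyl + enal).
Forward: α-methylene-γ-lactone first (C1–C2), chain joined at C11–C12, 1,2-dioxane second (O–C8, then O–C11), C5 added as a vinyl CH2, 14-membered ring last (C4–C5).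
Enabling feature: C5=C6 can be a plain vinyl group on the acetoxy carbon C7, and C4 the bromine-bearing carbon of an (E)-2-bromopropenyl group on lactone carbon C2. Hydroboration and alkyl–alkenyl coupling therefore close the ring without making a stereocentre, on a chain already bent by the cis-3,6-disubstituted dioxane and the cis-fused lactone.
Stereochemistry: C7/C8 from Sharpless epoxidation of geraniol (C8 inverted by perhydrolysis); C11 from a ligand-controlled Ni/Cr addition followed by two SN2 inversions; C1/C2 from a ligand-controlled, syn-selective chromium allylation; both (E)-alkenes from syn-hydrozirconation of but-2-yn-1-ol and pent-3-yn-1-ol.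
Key step: step 19

Remark: cembrane numbering of the target is used for all intermediates (C1 lactone β-carbon, C2 lactone O–CH, C7 acetoxy carbon, C8 and C11 peroxy carbons, C15–C17 the α-methylene acid unit). The ligand antipodes in steps 10 and 11 are assumed to be those that give the stated configurations, to be confirmed by Mosher ester analysis.

**Route**

Step 1
Reactants: 1 geraniol
Product: 2 (2S,3S)-2,3-epoxygeraniol
Conditions: t-BuOOH, Ti(OiPr)4 (cat.), L-(+)-diethyl tartrate (cat.), 4 Å MS, CH2Cl2, −20 °C
Reagents that add atoms: tert-butyl hydroperoxide, CC(C)(C)OO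
Why: Sharpless asymmetric epoxidation: the titanium tartrate complex binds the allylic hydroxyl and delivers oxygen only to the C2=C3 alkene, L-(+)-tartrate giving the (2S,3S) epoxide whose carbons become C7 (S, kept) and C8 (S, inverted later).

Step 2
Reactants: 2 (2S,3S)-2,3-epoxygeraniol
Product: 3 (2S,3S)-2,3-epoxygeranyl tert-butyldiphenylsilyl ether
Conditions: TBDPSCl, imidazole, CH2Cl2, 0 °C to rt
Reagents that add atoms: tert-butyl(chloro)diphenylsilane, CC(C)(C)[Si](Cl)(c1ccccc1)c1ccccc1
Why: Standard silylation of the primary alcohol; the acid-stable ether masks C6–OH through the chlorination and perhydrolysis and keeps an oxygen on C6 that steers epoxide opening to C8.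

Step 3
Reactants: 3 (2S,3S)-2,3-epoxygeranyl tert-butyldiphenylsilyl ether
Product: 5 3-[(2S,3S)-3-{[(tert-butyldiphenylsilyl)oxy]methyl}-2-methyloxiran-2-yl]propanal, via vicinal diol 4 (not isolated)
Conditions: OsO4 (cat.), NaIO4, 2,6-lutidine, 1,4-dioxane/H2O, rt
Reagents that add atoms: sodium periodate, [Na+].[O-]I(=O)(=O)=O (terminal oxidant; the aldehyde oxygen is delivered through catalytic osmium tetroxide, O=[Os](=O)(=O)=O)
Why: Lemieux–Johnson oxidation: dihydroxylation of the only alkene and periodate cleavage of diol 4 give the C11 aldehyde under buffered conditions that leave the epoxide and silyl ether intact.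

Step 4
Reactants: 6 pent-3-yn-1-ol
Product: 8 (3E)-4-iodopent-3-en-1-ol, via alkenylzirconocene 7 (not isolated)
Conditions: Cp2Zr(H)Cl (2.5 equiv), THF, rt to 40 °C; then I2, 0 °C
Reagents that add atoms: iodine, II
Why: Hydrozirconation–iodination: the first hydride equivalent is consumed by the hydroxyl, syn addition of Zr–H with equilibration places zirconium on the less hindered methyl-bearing carbon, and iodinolysis with retention gives the (E)-iodoalkene that becomes C12=C13.

Step 5
Reactants: 8 (3E)-4-iodopent-3-en-1-ol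
Product: 9 (3E)-4-iodopent-3-enal
Conditions: Dess–Martin periodinane, CH2Cl2, 0 °C to rt; used crude
Reagents that add atoms: none
Why: Dess–Martin oxidation under neutral conditions gives the β,γ-unsaturated aldehyde without moving the alkene into conjugation.

Step 6
Reactants: 9 (3E)-4-iodopent-3-enal; 10 methyl acrylate
Product: 11 methyl (5E)-3-hydroxy-6-iodo-2-methylidenehept-5-enoate (racemic)
Conditions: DABCO, 1,4-dioxane/H2O, rt
Reagents that add atoms: none
Why: Morita–Baylis–Hillman reaction: the DABCO–acrylate zwitterion adds to the aldehyde and β-elimination gives the α-methylene-β-hydroxy ester, whose racemic carbinol centre is erased in step 7.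

Step 7
Reactants: 11 methyl (5E)-3-hydroxy-6-iodo-2-methylidenehept-5-enoate
Product: 12 methyl (2Z,5E)-2-(bromomethyl)-6-iodohepta-2,5-dienoate
Conditions: NBS, Me2S, CH2Cl2, 0 °C to rt
Reagents that add atoms: N-bromosuccinimide, O=C1CCC(=O)N1Br
Why: Corey–Kim-type activation of the allylic alcohol and SN2′ attack of bromide with allylic transposition give the conjugated, thermodynamically favoured (Z)-2-(bromomethyl)enoate, a standard conversion of Baylis–Hillman alcohols.

Step 8
Reactants: 13 but-2-yn-1-ol
Product: 15 (2E)-3-bromobut-2-en-1-ol, via alkenylzirconocene 14 (not isolated)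
Conditions: Cp2Zr(H)Cl (2.5 equiv), THF, rt to 40 °C; then NBS, 0 °C
Reagents that add atoms: N-bromosuccinimide, O=C1CCC(=O)N1Br
Why: Hydrozirconation–bromination as in step 4: syn addition with zirconium on the methyl-bearing carbon and brominolysis with retention give the (E)-bromoalkene that becomes C3=C4.

Step 9
Reactants: 15 (2E)-3-bromobut-2-en-1-ol
Product: 16 (2E)-3-bromobut-2-enal
Conditions: MnO2, CH2Cl2, rt
Reagents that add atoms: none
Why: MnO2 oxidises the allylic alcohol selectively to the enal without E/Z isomerisation.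

Step 10
Reactants: 12 methyl (2Z,5E)-2-(bromomethyl)-6-iodohepta-2,5-dienoate; 16 (2E)-3-bromobut-2-enal
Product: 19 (4S,5R)-5-[(1E)-2-bromoprop-1-en-1-yl]-4-[(2E)-3-iodobut-2-en-1-yl]-3-methylideneoxolan-2-one, via silyl ether 17 (not isolated), via hydroxy ester 18 (not isolated)
Conditions: CrCl2 (10 mol %), chiral carbazole-bis(oxazoline) ligand (12 mol %), Mn powder, TMSCl, i-Pr2NEt (cat.), THF, rt; then 1 M HCl, THF
Reagents that add atoms: none
Why: Catalytic asymmetric Nozaki–Hiyama allylation with a 2-(alkoxycarbonyl)allyl bromide: the allylchromium reagent, whose C14 substituent lies trans to the ester, adds through its γ-carbon (C1) in a chair transition state to give the syn adduct, the ligand selects the aldehyde face (C2), and acid work-up cleaves the silyl ether and lactonises to the cis lactone; without nickel the alkenyl iodide and bromide are inert to divalent chromium.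

Step 11
Reactants: 19 cis-lactone bearing the alkenyl iodide and alkenyl bromide; 5 epoxy aldehyde
Product: 20 (11S)-allylic alcohol of the joined chain (C11–C12 bond formed)
Conditions: CrCl2 (cat.), chiral oxazoline–sulfonamide ligand, NiCl2·(2,9-dimethyl-1,10-phenanthroline) (cat.), Mn powder, Cp2ZrCl2, LiCl, MeCN, rt
Reagents that add atoms: none
Why: Catalytic asymmetric Nozaki–Hiyama–Kishi coupling: zerovalent nickel inserts into the alkenyl C–I bond much faster than into C–Br, the alkenyl group passes to chromium with retention of the (12E) geometry, and the ligand directs addition to one aldehyde face to set C11 (S); the neutral conditions spare the epoxide, silyl ether and lactone.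

Step 12
Reactants: 20 (11S)-allylic alcohol
Product: 21 (11R)-allylic chloride
Conditions: PPh3, hexachloroacetone, CH2Cl2, −20 to 0 °C
Reagents that add atoms: hexachloroacetone, O=C(C(Cl)(Cl)Cl)C(Cl)(Cl)Cl
Why: Appel-type chlorination: the alkoxyphosphonium ion is displaced by chloride in an SN2 step without allylic transposition, so the (11S) alcohol gives the (11R) chloride; no acid is generated, so the epoxide survives.

Step 13
Reactants: 21 (11R)-allylic chloride
Product: 22 (8R)-hydroperoxide, (7S)-alcohol (epoxide opened at C8)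
Conditions: anhydrous H2O2 in Et2O (excess), H3PMo12O40 (cat.), rt
Reagents that add atoms: hydrogen peroxide, OO
Why: Acid-catalysed perhydrolysis of a trisubstituted epoxide: H2O2 attacks the tertiary carbon C8 from the face opposite the oxirane oxygen (8S to 8R) while C7 keeps its oxygen and configuration, the C6 silyloxy group disfavouring attack at C7; the allylic chloride does not ionise in ether.

Step 14
Reactants: 22 chloro hydroperoxide
Product: 23 cis-3,6-disubstituted 1,2-dioxane with free C7–OH
Conditions: Cs2CO3, DMF (dilute), 0 °C to rt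
Reagents that add atoms: none
Why: Intramolecular SN2 alkylation of a hydroperoxide (6-exo-tet): the hydroperoxide is far more acidic and nucleophilic than the C7 hydroxyl, so its caesium salt displaces the allylic chloride with inversion (11R to 11S) and closes the 1,2-dioxane with the C7 and C12 branches cis.

Step 15
Reactants: 23 dioxane alcohol
Product: 24 C7 acetate
Conditions: Ac2O, DMAP (cat.), pyridine, CH2Cl2, rt
Reagents that add atoms: acetic anhydride, CC(=O)OC(C)=O
Why: DMAP-catalysed acetylation of the hindered secondary alcohol installs the C7 acetate of the target under conditions too weakly basic for Kornblum–DeLaMare cleavage of the peroxide.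

Step 16
Reactants: 24 C7 acetate, C6 silyl ether
Product: 25 primary C6 alcohol
Conditions: HF·pyridine, pyridine/THF, 0 °C to rt
Reagents that add atoms: none
Why: Fluoride desilylation under buffered acidic conditions frees the primary alcohol without acetyl migration and without touching the peroxide.

Step 17
Reactants: 25 primary C6 alcohol
Product: 26 α-acetoxy aldehyde (C6 = CHO)
Conditions: Dess–Martin periodinane, NaHCO3, CH2Cl2, 0 °C
Reagents that add atoms: none
Why: Buffered Dess–Martin oxidation gives the aldehyde under non-basic conditions, so C7 does not epimerise and the β-peroxide is not eliminated.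

Step 18
Reactants: 26 α-acetoxy aldehyde
Product: 27 seco precursor with C5=C6 vinyl group and C4 alkenyl bromide
Conditions: Ph3PCH3Br, KN(SiMe3)2, THF, −78 °C (ylide preformed, 1.05 equiv), then to 0 °C
Reagents that add atoms: methyltriphenylphosphonium bromide, C[P+](c1ccccc1)(c1ccccc1)c1ccccc1.[Br-]
Why: Wittig methylenation: the non-stabilised ylide adds to the aldehyde at −78 °C much faster than it enolises C7–H or adds to the exo-methylene lactone, and supplies C5 as the terminal CH2.

Step 19
Reactants: 27 seco precursor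
Product: 29 target (1S,2S,3E,7S,8R,11S,12E)-7-acetoxy-8,11-epidioxycembra-3,12,15(17)-trien-16,2-olide, via alkylborane 28 (not isolated)
Conditions: 9-BBN (1.5 equiv), THF, 0 °C to rt; then slow addition to Pd(dppf)Cl2 (20 mol %), AsPh3, Cs2CO3, DMF/THF/H2O, rt, about 1 mM
Reagents that add atoms: none
Why: 9-BBN adds anti-Markovnikov and chemoselectively to the monosubstituted C5=C6 alkene (the trisubstituted alkenes, the alkenyl bromide and the electron-poor exo-methylene react far more slowly), giving primary alkylborane 28 without a new stereocentre; zerovalent palladium then inserts into the C4–Br bond, the carbonate-activated borate transfers the C5 alkyl group and reductive elimination forms C4–C5 with retention of the (3E) geometry. The closest known reaction type is the B-alkyl Suzuki–Miyaura macrocyclisation of an alkenyl halide tethered to a terminal alkene. The 14-membered carbocycle is closed end to end by reductive elimination from a 15-membered palladacycle, and the same bond completes the bridge across C8/C11 of the 1,2-dioxane. No stereocentre is created; the alkene geometry comes from bromoenal 16. The selectivity needed is ring closure over oligomerisation and survival of the O–O bond, the acetate and the lactone: slow addition at high dilution, the turn imposed by the cis-3,6-disubstituted dioxane and the cis-fused lactone, room temperature and a mild carbonate base should secure it.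

**Compound list**
1 | geraniol, (2E)-3,7-dimethylocta-2,6-dien-1-ol | C/C(=C\CO)CCC=C(C)C | starting material
2 | (2S,3S)-2,3-epoxygeraniol, [(2S,3S)-3-methyl-3-(4-methylpent-3-en-1-yl)oxiran-2-yl]methanol | CC(C)=CCC[C@]1(C)O[C@H]1CO | intermediate
3 | tert-butyl{[(2S,3S)-3-methyl-3-(4-methylpent-3-en-1-yl)oxiran-2-yl]methoxy}diphenylsilane | CC(C)=CCC[C@]1(C)O[C@H]1CO[Si](c1ccccc1)(c1ccccc1)C(C)(C)C | intermediate
4 | vicinal diol from dihydroxylation of the distal alkene of 3 (both carbinol epimers; not isolated) | CC(C)(O)C(O)CC[C@]1(C)O[C@H]1CO[Si](c1ccccc1)(c1ccccc1)C(C)(C)C | intermediate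
5 | 3-[(2S,3S)-3-{[(tert-butyldiphenylsilyl)oxy]methyl}-2-methyloxiran-2-yl]propanal (CHO = C11) | O=CCC[C@]1(C)O[C@H]1CO[Si](c1ccccc1)(c1ccccc1)C(C)(C)C | intermediate
6 | pent-3-yn-1-ol | CC#CCCO | starting material
7 | O-zirconated (E)-alkenylzirconocene chloride from 6 (Zr on the methyl-bearing carbon, syn to H; not isolated) | C/C(=C\CCO[Zr](Cl)(C1C=CC=C1)C1C=CC=C1)[Zr](Cl)(C1C=CC=C1)C1C=CC=C1 | intermediate
8 | (3E)-4-iodopent-3-en-1-ol | OCC/C=C(/I)C | intermediate
9 | (3E)-4-iodopent-3-enal | O=CC/C=C(/I)C | intermediate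
10 | methyl acrylate | C=CC(=O)OC | starting material
11 | methyl (5E)-3-hydroxy-6-iodo-2-methylidenehept-5-enoate (racemic) | COC(=O)C(=C)C(O)C/C=C(/I)C | intermediate
12 | methyl (2Z,5E)-2-(bromomethyl)-6-iodohepta-2,5-dienoate | COC(=O)/C(CBr)=C/C/C=C(/I)C | intermediate
13 | but-2-yn-1-ol | CC#CCO | starting material
14 | O-zirconated (E)-alkenylzirconocene chloride from 13 (not isolated) | C/C(=C\CO[Zr](Cl)(C1C=CC=C1)C1C=CC=C1)[Zr](Cl)(C1C=CC=C1)C1C=CC=C1 | intermediate
15 | (2E)-3-bromobut-2-en-1-ol | OC/C=C(\C)Br | intermediate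
16 | (2E)-3-bromobut-2-enal | O=C/C=C(\C)Br | intermediate
17 | trimethylsilyl ether of 18 (not isolated) | COC(=O)C(=C)[C@H](C/C=C(/I)C)[C@@H](O[Si](C)(C)C)/C=C(\C)Br | intermediate
18 | methyl (3S,5E)-3-[(1R,2E)-3-bromo-1-hydroxybut-2-en-1-yl]-6-iodo-2-methylidenehept-5-enoate (syn adduct; not isolated) | COC(=O)C(=C)[C@H](C/C=C(/I)C)[C@@H](O)/C=C(\C)Br | intermediate
19 | (4S,5R)-5-[(1E)-2-bromoprop-1-en-1-yl]-4-[(2E)-3-iodobut-2-en-1-yl]-3-methylideneoxolan-2-one (cis lactone) | C=C1C(=O)O[C@@H](/C=C(\C)Br)[C@H]1C/C=C(C)/I | intermediate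
20 | (4S,5R)-5-[(1E)-2-bromoprop-1-en-1-yl]-4-[(2E,4S)-6-[(2S,3S)-3-{[(tert-butyldiphenylsilyl)oxy]methyl}-2-methyloxiran-2-yl]-4-hydroxy-3-methylhex-2-en-1-yl]-3-methylideneoxolan-2-one | C=C1C(=O)O[C@@H](/C=C(\C)Br)[C@H]1C/C=C(C)/[C@@H](O)CC[C@]1(C)O[C@H]1CO[Si](c1ccccc1)(c1ccccc1)C(C)(C)C | intermediate
21 | the (2E,4R)-4-chloro analogue of 20 (11R chloride) | C=C1C(=O)O[C@@H](/C=C(\C)Br)[C@H]1C/C=C(C)/[C@H](Cl)CC[C@]1(C)O[C@H]1CO[Si](c1ccccc1)(c1ccccc1)C(C)(C)C | intermediate
22 | (4S,5R)-5-[(1E)-2-bromoprop-1-en-1-yl]-4-[(2E,4R,7R,8S)-9-[(tert-butyldiphenylsilyl)oxy]-4-chloro-7-hydroperoxy-8-hydroxy-3,7-dimethylnon-2-en-1-yl]-3-methylideneoxolan-2-one | C=C1C(=O)O[C@@H](/C=C(\C)Br)[C@H]1C/C=C(C)/[C@H](Cl)CC[C@@](C)(OO)[C@@H](O)CO[Si](c1ccccc1)(c1ccccc1)C(C)(C)C | intermediate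
23 | (4S,5R)-5-[(1E)-2-bromoprop-1-en-1-yl]-4-[(2E)-3-{(3S,6R)-6-[(1S)-2-[(tert-butyldiphenylsilyl)oxy]-1-hydroxyethyl]-6-methyl-1,2-dioxan-3-yl}but-2-en-1-yl]-3-methylideneoxolan-2-one | C=C1C(=O)O[C@@H](/C=C(\C)Br)[C@H]1C/C=C(/[C@@H]1CC[C@@]([C@H](CO[Si](c2ccccc2)(c2ccccc2)C(C)(C)C)O)(C)OO1)C | intermediate
24 | acetate of 23: dioxane C6 bears (1S)-1-acetoxy-2-[(tert-butyldiphenylsilyl)oxy]ethyl | C=C1C(=O)O[C@@H](/C=C(\C)Br)[C@H]1C/C=C(/[C@@H]1CC[C@@]([C@H](CO[Si](c2ccccc2)(c2ccccc2)C(C)(C)C)OC(C)=O)(C)OO1)C | intermediate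
25 | desilylated 24: dioxane C6 bears (1S)-1-acetoxy-2-hydroxyethyl | C=C1C(=O)O[C@@H](/C=C(\C)Br)[C@H]1C/C=C(/[C@@H]1CC[C@@]([C@H](CO)OC(C)=O)(C)OO1)C | intermediate
26 | aldehyde: dioxane C6 bears (1R)-1-acetoxy-2-oxoethyl (same geometry as 25; the descriptor changes by priority only) | C=C1C(=O)O[C@@H](/C=C(\C)Br)[C@H]1C/C=C(/[C@@H]1CC[C@@]([C@H](C=O)OC(C)=O)(C)OO1)C | intermediate
27 | (4S,5R)-4-[(2E)-3-{(3S,6R)-6-[(1S)-1-acetoxyprop-2-en-1-yl]-6-methyl-1,2-dioxan-3-yl}but-2-en-1-yl]-5-[(1E)-2-bromoprop-1-en-1-yl]-3-methylideneoxolan-2-one | C=C1C(=O)O[C@@H](/C=C(\C)Br)[C@H]1C/C=C(/[C@@H]1CC[C@@]([C@H](C=C)OC(C)=O)(C)OO1)C | intermediate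
28 | C5 9-borabicyclo[3.3.1]nonan-9-yl borane from 27: dioxane C6 bears (1S)-1-acetoxy-3-(9-BBN)propyl (not isolated) | C=C1C(=O)O[C@@H](/C=C(\C)Br)[C@H]1C/C=C(/[C@@H]1CC[C@@]([C@H](CCB2C3CCCC2CCC3)OC(C)=O)(C)OO1)C | intermediate
29 | (1S,2S,3E,7S,8R,11S,12E)-7-acetoxy-8,11-epidioxycembra-3,12,15(17)-trien-16,2-olide | C=C1C(=O)O[C@H]2/C=C(\C)CC[C@H](OC(C)=O)[C@@]3(C)CC[C@H](OO3)/C(C)=C/C[C@@H]12 | target

**Step count and risks**
Total: 19 steps. Longest linear sequence: 14 steps (steps 4–7, 10, 11–19, from pent-3-yn-1-ol).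

Step 19 (ring closure). What may go wrong: attack of the borane or of zerovalent palladium on the O–O bond, and consumption of the exo-methylene lactone by hydroboration or base-induced conjugate addition during the slow high-dilution coupling. Fallback: set out from 27 and mask the acrylate before the metal chemistry. Conjugate addition of dimethylamine (THF, 0 °C) should give the 17-dimethylamino lactone F1. Hydroboration (9-BBN, one extra equivalent for the amine) gives the borane F2, and the same palladium conditions should close the ring to the amino macrocycle F3. N-Methylation (MeI) to the ammonium iodide F4 and elimination with aqueous NaHCO3 return to the route at 29.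

Step 14 (dioxane closure). What may go wrong: the hindered tertiary peroxide anion displaces the secondary allylic chloride too slowly, so that elimination, allylic transposition, conjugate addition to the lactone or ionisation with loss of configuration at C11 compete. Fallback with the order of C–O bond formation reversed: set out from 21 and displace the chloride with the small external nucleophile 2-methoxyprop-2-yl hydroperoxide (CsOH·H2O, DMF, 0 °C) to give the (11S) peroxyketal F5. Mild acid (pyridinium p-toluenesulfonate, MeOH/CH2Cl2) frees the secondary hydroperoxide F6, which under the same acid should open the epoxide at the tertiary C8 in a 6-exo mode with inversion and so rejoin the route at 23.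

Step 11 (fragment union). What may go wrong: incomplete discrimination of the alkenyl iodide from the alkenyl bromide, and poor facial selectivity in the addition to an unbranched aldehyde. Fallback: set out from 19 and 5 and couple without chiral ligand (stoichiometric CrCl2, catalytic NiCl2, DMSO) to give 20 mixed with its (11R) epimer F7. Oxidation of the mixture with Dess–Martin periodinane gives the enone F8, and Corey–Bakshi–Shibata reduction with the (R)-methyl oxazaborolidine and catecholborane should return the (11S) alcohol 20.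

**Further compounds**
F1 | step 19 | dimethylamine adduct of 27, 3-[(dimethylamino)methyl] lactone (C15 epimers) | CN(C)CC1C(=O)O[C@@H](/C=C(\C)Br)[C@H]1C/C=C(/[C@@H]1CC[C@@]([C@H](C=C)OC(C)=O)(C)OO1)C
F2 | step 19 | C5 9-BBN borane of F1 | CN(C)CC1C(=O)O[C@@H](/C=C(\C)Br)[C@H]1C/C=C(/[C@@H]1CC[C@@]([C@H](CCB2C3CCCC2CCC3)OC(C)=O)(C)OO1)C
F3 | step 19 | macrocyclic 17-(dimethylamino)-15,17-dihydro derivative of 29 | CN(C)CC1C(=O)O[C@H]2/C=C(\C)CC[C@H](OC(C)=O)[C@@]3(C)CC[C@H](OO3)/C(C)=C/C[C@@H]12
F4 | step 19 | trimethylammonium iodide from F3 | C[N+](C)(C)CC1C(=O)O[C@H]2/C=C(\C)CC[C@H](OC(C)=O)[C@@]3(C)CC[C@H](OO3)/C(C)=C/C[C@@H]12.[I-]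
F5 | step 14 | (11S) 2-methoxyprop-2-yl peroxide of the epoxide series | C=C1C(=O)O[C@@H](/C=C(\C)Br)[C@H]1C/C=C(C)/[C@@H](OOC(C)(C)OC)CC[C@]1(C)O[C@H]1CO[Si](c1ccccc1)(c1ccccc1)C(C)(C)C
F6 | step 14 | (11S) allylic hydroperoxide of the epoxide series | C=C1C(=O)O[C@@H](/C=C(\C)Br)[C@H]1C/C=C(C)/[C@@H](OO)CC[C@]1(C)O[C@H]1CO[Si](c1ccccc1)(c1ccccc1)C(C)(C)C
F7 | step 11 | (11R) epimer of 20 | C=C1C(=O)O[C@@H](/C=C(\C)Br)[C@H]1C/C=C(C)/[C@H](O)CC[C@]1(C)O[C@H]1CO[Si](c1ccccc1)(c1ccccc1)C(C)(C)C
F8 | step 11 | C11 enone from 20 and F7 | C=C1C(=O)O[C@@H](/C=C(\C)Br)[C@H]1C/C=C(C)/C(=O)CC[C@]1(C)O[C@H]1CO[Si](c1ccccc1)(c1ccccc1)C(C)(C)C
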